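**Plan**

1. Retrosynthesis: ring C is opened at O1–C2 and the C3 oxygen removed (Algar–Flynn–Oyamada). The C2–C3 bond is then cut to an acetophenone and 4-(methoxymethoxy)benzaldehyde, and the C4–C4a bond to a lithiated ether of 2-lavandulylphloroglucinol.
2. Ring A is cut between C5 and a neighbouring ring CH (C5–C6, which equals C5–C4a in the symmetric triol). This unfolds it to methyl 4-lavandulyl-3,5-dioxohexanoate, which is cut further at its acetyl group, its ester carbon, the prenyl C=C and the C1–C2 bond of limonene.
3. Enabling feature: ring A is a phloroglucinol (oxygens on C5, C7, C8a) whose C8 carries the side chain between two oxygens, so C8 is the central carbon of a 1,3,5-tricarbonyl chain. The stereocentre with its isopropenyl group and two CH2 neighbours is C4 of (R)-limonene, whose C5, C6, C1 and C7 become the benzylic CH2, C8, an adjacent C–O carbon and a ring CH.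
4. Forward: the limonene ring is cleaved, the chain is built (Wittig, carbomethoxylation, dianion acetylation), ring A is closed (step 6), the acetyl group is put on by ortho-lithiation, the chalcone is made, ring C is closed oxidatively (step 12) and the MOM groups are removed.
5. Stereochemistry: the only stereocentre is bought with (R)-limonene and is never α to a carbonyl. Its descriptor changes from R to S from compound 11 onward only because the CIP priorities of its two CH2 arms swap.

Key step: step 6

Assumption: 8, 10 and 20 are purchased; C6 and C4a are equivalent in the symmetric triol 14, so flavone numbering is fixed only when step 8 acylates one of them; "lavandulyl" means 5-methyl-2-(prop-1-en-2-yl)hex-4-en-1-yl.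

**Step 1**
Reactants: 1 (R)-(+)-limonene
Product: 2 (4R)-limonene 1,2-oxide (cis/trans mixture)
Conditions: mCPBA (1.0 equiv), NaHCO3, CH2Cl2, 0 °C
Reagents that add atoms: mCPBA, O=C(OO)c1cccc(Cl)c1
Why: Prilezhaev epoxidation, in which the trisubstituted ring alkene is more electron-rich than the 1,1-disubstituted isopropenyl group and should take the single equivalent of peracid first; the two new epoxide centres form unselectively but are erased in step 2, and C4 is untouched.

**Step 2**
Reactants: 2 (4R)-limonene 1,2-oxide
Product: 4 (3R)-6-oxo-3-(prop-1-en-2-yl)heptanal, via limonene-1,2-diol 3 (not isolated)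
Conditions: H5IO6 (1.2 equiv), THF–H2O, 0 °C → rt
Reagents that add atoms: water, O
Why: Periodic acid hydrolyses the epoxide to diol 3 and cleaves it in the same flask (Malaprade glycol cleavage), so both epoxide diastereomers converge on one keto-aldehyde whose stereocentre is β to the aldehyde and cannot epimerise by enolisation.

**Step 3**
Reactants: 4 (3R)-6-oxo-3-(prop-1-en-2-yl)heptanal; 5 isopropyltriphenylphosphonium iodide
Product: 7 (5R)-8-methyl-5-(prop-1-en-2-yl)non-7-en-2-one, via isopropylidenetriphenylphosphorane 6 (not isolated)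
Conditions: 5, n-BuLi (1.0 equiv each), THF, 0 °C; then added to 4, THF, −78 → 0 °C
Reagents that add atoms: none
Why: Wittig olefination, in which the non-stabilised ylide 6 should react with the aldehyde much faster than with the methyl ketone at −78 °C when one equivalent is added to 4; the new alkene is trisubstituted with two identical methyl groups, so no E/Z question arises.

**Step 4**
Reactants: 7 (5R)-8-methyl-5-(prop-1-en-2-yl)non-7-en-2-one; 8 dimethyl carbonate
Product: 9 methyl (6R)-9-methyl-3-oxo-6-(prop-1-en-2-yl)dec-8-enoate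
Conditions: NaH (2.5 equiv), 8 (excess), THF, reflux; then AcOH, 0 °C
Reagents that add atoms: none
Why: Crossed Claisen condensation (carbomethoxylation) of a methyl ketone with a dialkyl carbonate, which under these equilibrating conditions takes place at the methyl group and is driven by formation of the β-keto ester enolate, as in the same conversion of 6-methylhept-5-en-2-one.

**Step 5**
Reactants: 9 methyl (6R)-9-methyl-3-oxo-6-(prop-1-en-2-yl)dec-8-enoate; 10 N-methoxy-N-methylacetamide
Product: 12 methyl 4-[(2S)-lavandulyl]-3,5-dioxohexanoate, via keto ester dianion 11 (not isolated)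
Conditions: LDA (2.3 equiv), THF, −78 → 0 °C; then 10, −78 → 0 °C; aq. NH4Cl
Reagents that add atoms: none
Why: γ-Acylation of a β-keto ester dianion (Weinreb ketone synthesis at the more basic γ-carbanion), in which the second deprotonation occurs at the CH2 next to the ketone and the chelated tetrahedral adduct holds until work-up, so the acetyl group lands on the carbon bearing the side chain without a choice between the two α-positions of a ketone.

**Step 6**
Reactants: 12 methyl 4-[(2S)-lavandulyl]-3,5-dioxohexanoate
Product: 14 2-[(2S)-lavandulyl]benzene-1,3,5-triol, via 2-lavandulylcyclohexane-1,3,5-trione 13 (not isolated)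
Conditions: KOtBu (3 equiv), t-BuOH–THF, 65 °C, Ar; then 1 M HCl, 0 °C
Reagents that add atoms: none
Why: tert-Butoxide equilibrates the enolates of 12 through t-BuOH, and the minor enolate of the terminal methyl ketone (C6 of the hexanoate) attacks the ester carbonyl C1; the tetrahedral intermediate loses methoxide to give trione 13, which tautomerises at once to the phloroglucinolate and gives 14 on acidification. The reaction type is the intramolecular Claisen (Dieckmann-type) acylation of a ketone enolate by an ester, known for 3,5-dioxohexanoate esters going to phloroglucinols and the chemical counterpart of the polyketide synthase cyclisation. Ring A closes in a 6-exo-trig mode at the ester carbonyl (enolate carbon to acyl carbon through a six-membered transition state). No stereocentre is created: C4 of 12 is flattened on aromatisation, and the side-chain centre, which is neither α to a carbonyl nor conjugated, is carried through unchanged. The step needs C-acylation to beat O-acylation (the 4-hydroxy-2-pyrone) and retro-Claisen cleavage; the pyrone is reopened by the methoxide its formation releases whereas aromatisation to the phloroglucinolate is irreversible, and the poorly nucleophilic tert-butoxide, used in place of methoxide in methanol, should keep deacylation of the 4-substituted β-diketone slow. Because the side chain sits on the central carbon of the tricarbonyl chain, the only six-membered C-acylation delivers it between two hydroxyls of a symmetrical triol, so no regiochemical question arises.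

**Step 7**
Reactants: 14 2-[(2S)-lavandulyl]benzene-1,3,5-triol
Product: 15 1,3,5-tris(methoxymethoxy)-2-[(2S)-lavandulyl]benzene
Conditions: NaH (3.5 equiv), MOMCl (3.5 equiv), DMF, 0 °C → rt
Reagents that add atoms: chloromethyl methyl ether (MOMCl), COCCl
Why: Williamson-type O-alkylation of the phenoxides with the hard electrophile MOMCl, which masks the air-sensitive triol and provides the ortho-directing groups for step 8.

**Step 8**
Reactants: 15 1,3,5-tris(methoxymethoxy)-2-[(2S)-lavandulyl]benzene; 10 N-methoxy-N-methylacetamide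
Product: 17 1-[2,4,6-tris(methoxymethoxy)-3-[(2S)-lavandulyl]phenyl]ethan-1-one, via aryllithium 16 (not isolated)
Conditions: n-BuLi (1.2 equiv), THF, 0 °C; then 10, −78 → 0 °C; aq. NH4Cl
Reagents that add atoms: none
Why: Directed ortho-metalation followed by Weinreb ketone synthesis, in which n-BuLi removes the ring proton flanked by two MOM ethers (the two free positions are equivalent) and aryllithium 16 is acetylated once by 10; this avoids the Lewis or Brønsted acid of a Friedel–Crafts or Hoesch acylation, which would add the phenols across the side-chain alkenes.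

**Step 9**
Reactants: 17 1-[2,4,6-tris(methoxymethoxy)-3-[(2S)-lavandulyl]phenyl]ethan-1-one
Product: 18 1-[2,4,6-trihydroxy-3-[(2S)-lavandulyl]phenyl]ethan-1-one
Conditions: HCl (0.5 M) in MeOH, 40 °C
Reagents that add atoms: none
Why: Acid-catalysed acetal methanolysis, using the dilute methanolic HCl at mild temperature that is usual for removing MOM groups from ortho-prenylated phenols; the symmetric tris-ether cannot be differentiated, so all three groups are removed and leave as dimethoxymethane.

**Step 10**
Reactants: 18 1-[2,4,6-trihydroxy-3-[(2S)-lavandulyl]phenyl]ethan-1-one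
Product: 19 1-[2-hydroxy-4,6-bis(methoxymethoxy)-3-[(2S)-lavandulyl]phenyl]ethan-1-one
Conditions: MOMCl (2.2 equiv), i-Pr2NEt, CH2Cl2, 0 °C
Reagents that add atoms: chloromethyl methyl ether (MOMCl), COCCl
Why: Regioselective O-alkylation, in which the 4-OH (para to the acetyl, not hydrogen-bonded) and the unhindered 6-OH should react while the 2-OH, wedged between the acetyl group and the side chain, is held in a buttressed hydrogen bond to the carbonyl and is sterically shielded, so the hydroxyl that must become O1 stays free.

**Step 11**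
Reactants: 19 1-[2-hydroxy-4,6-bis(methoxymethoxy)-3-[(2S)-lavandulyl]phenyl]ethan-1-one; 20 4-(methoxymethoxy)benzaldehyde
Product: 21 (E)-1-[2-hydroxy-4,6-bis(methoxymethoxy)-3-[(2S)-lavandulyl]phenyl]-3-[4-(methoxymethoxy)phenyl]prop-2-en-1-one
Conditions: KOH, EtOH, rt; then AcOH
Reagents that add atoms: none
Why: Claisen–Schmidt condensation, in which the methyl ketone enolate adds to the non-enolisable aldehyde and E1cB dehydration gives the (E)-chalcone.

**Step 12**
Reactants: 21 (E)-chalcone
Product: 23 3-hydroxy-5,7-bis(methoxymethoxy)-2-[4-(methoxymethoxy)phenyl]-8-[(2S)-lavandulyl]-4H-chromen-4-one, via dihydroflavonol 22 (not isolated)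
Conditions: 30% H2O2, aq. NaOH, MeOH, 0 °C → rt; then AcOH
Reagents that add atoms: hydrogen peroxide, OO
Why: Algar–Flynn–Oyamada reaction, in which the 2'-phenoxide closes ring C at the β-carbon (6-endo) with hydroxylation at C3 to dihydroflavonol 22, which is oxidised on to the flavonol; the nucleophilic hydroperoxide leaves the isolated side-chain alkenes alone (methanol, not a nitrile, as solvent), the C2/C3 centres of 22 are transient, and since only the hydroxyl next to the side chain is free the side chain ends up on C8.

**Step 13**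
Reactants: 23 protected flavonol
Product: 24 3,5,7-trihydroxy-2-(4-hydroxyphenyl)-8-[(2S)-lavandulyl]-4H-chromen-4-one
Conditions: HCl (0.5 M) in MeOH, 40 °C
Reagents that add atoms: none
Why: Acid-catalysed acetal methanolysis as in step 9, under the mild conditions used for MOM ethers of 8-prenylated flavonoids, frees the 5-, 7- and 4'-hydroxyls without touching the stereocentre.

**Compound list**

1 | (R)-(+)-limonene | CC1=CC[C@@H](CC1)C(C)=C | starting material
2 | (4R)-limonene 1,2-oxide (cis/trans mixture at C1/C2) | C=C(C)[C@@H]1CCC2(C)OC2C1 | intermediate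
3 | (4R)-limonene-1,2-diol (diastereomer mixture) | C=C(C)[C@@H]1CCC(C)(O)C(O)C1 | intermediate (not isolated)
4 | (3R)-6-oxo-3-(prop-1-en-2-yl)heptanal | C=C(C)[C@@H](CC=O)CCC(C)=O | intermediate
5 | isopropyltriphenylphosphonium iodide | CC(C)[P+](c1ccccc1)(c1ccccc1)c1ccccc1.[I-] | starting material
6 | isopropylidenetriphenylphosphorane | CC(C)=P(c1ccccc1)(c1ccccc1)c1ccccc1 | intermediate (not isolated)
7 | (5R)-8-methyl-5-(prop-1-en-2-yl)non-7-en-2-one | C=C(C)[C@@H](CC=C(C)C)CCC(C)=O | intermediate
8 | dimethyl carbonate | COC(=O)OC | starting material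
9 | methyl (6R)-9-methyl-3-oxo-6-(prop-1-en-2-yl)dec-8-enoate | C=C(C)[C@@H](CC=C(C)C)CCC(=O)CC(=O)OC | intermediate
10 | N-methoxy-N-methylacetamide | CC(=O)N(C)OC | starting material
11 | dilithium bis-enolate (2,4-dianion) of 9 | C=C(C)[C@@H](CC=C(C)C)CC=C(O[Li])C=C(O[Li])OC | intermediate (not isolated)
12 | methyl 4-[(2S)-5-methyl-2-(prop-1-en-2-yl)hex-4-en-1-yl]-3,5-dioxohexanoate (C4 epimers and enol forms) | C=C(C)[C@@H](CC=C(C)C)CC(C(C)=O)C(=O)CC(=O)OC | intermediate
13 | 2-[(2S)-lavandulyl]cyclohexane-1,3,5-trione | C=C(C)[C@@H](CC=C(C)C)CC1C(=O)CC(=O)CC1=O | intermediate (not isolated)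
14 | 2-[(2S)-5-methyl-2-(prop-1-en-2-yl)hex-4-en-1-yl]benzene-1,3,5-triol (2-lavandulylphloroglucinol) | C=C(C)[C@@H](CC=C(C)C)Cc1c(O)cc(O)cc1O | intermediate
15 | 1,3,5-tris(methoxymethoxy)-2-[(2S)-lavandulyl]benzene | C=C(C)[C@@H](CC=C(C)C)Cc1c(OCOC)cc(OCOC)cc1OCOC | intermediate
16 | 2,4,6-tris(methoxymethoxy)-3-[(2S)-lavandulyl]phenyllithium | C=C(C)[C@@H](CC=C(C)C)Cc1c(OCOC)cc(OCOC)c([Li])c1OCOC | intermediate (not isolated)
17 | 1-[2,4,6-tris(methoxymethoxy)-3-[(2S)-lavandulyl]phenyl]ethan-1-one | C=C(C)[C@@H](CC=C(C)C)Cc1c(OCOC)cc(OCOC)c(C(C)=O)c1OCOC | intermediate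
18 | 1-[2,4,6-trihydroxy-3-[(2S)-lavandulyl]phenyl]ethan-1-one | C=C(C)[C@@H](CC=C(C)C)Cc1c(O)cc(O)c(C(C)=O)c1O | intermediate
19 | 1-[2-hydroxy-4,6-bis(methoxymethoxy)-3-[(2S)-lavandulyl]phenyl]ethan-1-one | C=C(C)[C@@H](CC=C(C)C)Cc1c(OCOC)cc(OCOC)c(C(C)=O)c1O | intermediate
20 | 4-(methoxymethoxy)benzaldehyde | COCOc1ccc(C=O)cc1 | starting material
21 | (E)-1-[2-hydroxy-4,6-bis(methoxymethoxy)-3-[(2S)-lavandulyl]phenyl]-3-[4-(methoxymethoxy)phenyl]prop-2-en-1-one | C=C(C)[C@@H](CC=C(C)C)Cc1c(OCOC)cc(OCOC)c(C(=O)/C=C/c2ccc(OCOC)cc2)c1O | intermediate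
22 | 3-hydroxy-5,7-bis(methoxymethoxy)-2-[4-(methoxymethoxy)phenyl]-8-[(2S)-lavandulyl]chroman-4-one (C2/C3 mixture) | C=C(C)[C@@H](CC=C(C)C)Cc1c(OCOC)cc(OCOC)c2C(=O)C(O)C(c3ccc(OCOC)cc3)Oc12 | intermediate (not isolated)
23 | 3-hydroxy-5,7-bis(methoxymethoxy)-2-[4-(methoxymethoxy)phenyl]-8-[(2S)-lavandulyl]-4H-chromen-4-one | C=C(C)[C@@H](CC=C(C)C)Cc1c(OCOC)cc(OCOC)c2c(=O)c(O)c(-c3ccc(OCOC)cc3)oc12 | intermediate
24 | 3,5,7-trihydroxy-2-(4-hydroxyphenyl)-8-[(2S)-5-methyl-2-(prop-1-en-2-yl)hex-4-en-1-yl]-4H-chromen-4-one | C=C(C)[C@@H](CC=C(C)C)Cc1c(O)cc(O)c2c(=O)c(O)c(-c3ccc(O)cc3)oc12 | target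

**Total step count:** 13
**Longest linear sequence:** 13 steps (1 to 24); 5, 8, 10 and 20 are purchased.

**Steps most likely to fail**

1. Step 6. The attacking methyl group is the least acidic site of 12, so ring closure may be outrun by retro-Claisen loss of the acetyl group from the 4-substituted β-diketone, or the material may rest as the lactone. Fallback: activate the nucleophilic carbon with the acetyl group the target needs anyway. Setting out from 12, the trianion (LDA, 3.3 equiv, THF, −78 → 0 °C) would be acetylated at the terminal methyl with 10 to give methyl 4-[(2S)-lavandulyl]-3,5,7-trioxooctanoate F1. Strong aqueous alkali (2 M KOH, rt, then cold dilute acid), which steers 3,5,7-triketo esters to the Claisen rather than the aldol mode, should then close the same ring-A bond from the now doubly activated C6 methylene. This gives the acetophenone directly and returns to the route at 18, so steps 7–9 are not needed.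

2. Step 12. With an alkoxy group at C6' the phenoxide may close the five-membered ring at the α-carbon instead of the six-membered ring at the β-carbon, diverting material to the aurone. Fallback: build the flavone first and oxidise C3 afterwards. Setting out from 19, the free hydroxyl would be esterified with 4-(methoxymethoxy)benzoyl chloride (pyridine, DMAP) to 2-acetyl-3,5-bis(methoxymethoxy)-6-[(2S)-lavandulyl]phenyl 4-(methoxymethoxy)benzoate F2. Baker–Venkataraman rearrangement (KOH, pyridine, 50 °C) would give 1-[2-hydroxy-4,6-bis(methoxymethoxy)-3-[(2S)-lavandulyl]phenyl]-3-[4-(methoxymethoxy)phenyl]propane-1,3-dione F3. Cyclodehydration in buffered acetic acid (NaOAc, AcOH, 80 °C) would give 5,7-bis(methoxymethoxy)-2-[4-(methoxymethoxy)phenyl]-8-[(2S)-lavandulyl]-4H-chromen-4-one F4. C3 lithiation (LDA, THF, −78 °C), trapping with B(OMe)3 and perborate oxidation of the boronate, which does not touch isolated alkenes, would return to the route at 23.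

3. Step 13 (the same hazard applies to step 9). The acid needed for acetal cleavage may protonate the isopropenyl or prenyl double bond and let the freed 7-hydroxyl add to the cation (chroman formation) before all MOM groups are off. Fallback: ethers that are removed under neutral conditions. Setting out from 18, allyl bromide and K2CO3 in acetone should give 1-[4,6-bis(allyloxy)-2-hydroxy-3-[(2S)-lavandulyl]phenyl]ethan-1-one F5 with the same selectivity as step 10. Claisen–Schmidt condensation with 4-(allyloxy)benzaldehyde would give (E)-1-[4,6-bis(allyloxy)-2-hydroxy-3-[(2S)-lavandulyl]phenyl]-3-[4-(allyloxy)phenyl]prop-2-en-1-one F6. The Algar–Flynn–Oyamada reaction would give 5,7-bis(allyloxy)-2-[4-(allyloxy)phenyl]-3-hydroxy-8-[(2S)-lavandulyl]-4H-chromen-4-one F7. Pd(0)-catalysed allyl transfer (Pd(PPh3)4, K2CO3, MeOH, rt) would return to the route at 24.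

**Further compounds**

F1 | step 6 | methyl 4-[(2S)-lavandulyl]-3,5,7-trioxooctanoate | C=C(C)[C@@H](CC=C(C)C)CC(C(=O)CC(C)=O)C(=O)CC(=O)OC
F2 | step 12 | 2-acetyl-3,5-bis(methoxymethoxy)-6-[(2S)-lavandulyl]phenyl 4-(methoxymethoxy)benzoate | C=C(C)[C@@H](CC=C(C)C)Cc1c(OCOC)cc(OCOC)c(C(C)=O)c1OC(=O)c2ccc(OCOC)cc2
F3 | step 12 | 1-[2-hydroxy-4,6-bis(methoxymethoxy)-3-[(2S)-lavandulyl]phenyl]-3-[4-(methoxymethoxy)phenyl]propane-1,3-dione | C=C(C)[C@@H](CC=C(C)C)Cc1c(OCOC)cc(OCOC)c(C(=O)CC(=O)c2ccc(OCOC)cc2)c1O
F4 | step 12 | 5,7-bis(methoxymethoxy)-2-[4-(methoxymethoxy)phenyl]-8-[(2S)-lavandulyl]-4H-chromen-4-one | C=C(C)[C@@H](CC=C(C)C)Cc1c(OCOC)cc(OCOC)c2c(=O)cc(-c3ccc(OCOC)cc3)oc12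
F5 | step 13 | 1-[4,6-bis(allyloxy)-2-hydroxy-3-[(2S)-lavandulyl]phenyl]ethan-1-one | C=C(C)[C@@H](CC=C(C)C)Cc1c(OCC=C)cc(OCC=C)c(C(C)=O)c1O
F6 | step 13 | (E)-1-[4,6-bis(allyloxy)-2-hydroxy-3-[(2S)-lavandulyl]phenyl]-3-[4-(allyloxy)phenyl]prop-2-en-1-one | C=C(C)[C@@H](CC=C(C)C)Cc1c(OCC=C)cc(OCC=C)c(C(=O)/C=C/c2ccc(OCC=C)cc2)c1O
F7 | step 13 | 5,7-bis(allyloxy)-2-[4-(allyloxy)phenyl]-3-hydroxy-8-[(2S)-lavandulyl]-4H-chromen-4-one | C=C(C)[C@@H](CC=C(C)C)Cc1c(OCC=C)cc(OCC=C)c2c(=O)c(O)c(-c3ccc(OCC=C)cc3)oc12
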